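**Plan** (skeleton atoms carry labdane numbers C1–C20)

1. Retrosynthesis: the two acetates come from diol 23. Ring A and the ring fusion are then cut together at C2–C3 and C5–C10, which opens enone ester 18 to the acyclic keto aldehyde 14. 14 is cut at C7=C8 (olefination), C8–C9 (allylic alkylation) and C9–C10 (Morita–Baylis–Hillman).
2. Enabling feature: with a carbonyl at C1, C10 and C2 are the two α-carbons of one ketone. C5 is the δ-carbon of the 2,4-dienoate formed by the C17 carboxyl on C8 and the C7=C8/C5=C6 alkenes. C3 sits on quaternary C4 as a non-enolisable aldehyde. A C20 methylidene on C10 lets a hydride switch on C10 alone and becomes the angular methyl.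
3. Forward order: C9 and C11–C16 from (S)-citronellol, then C9–C10, C8–C9, C7=C8. One flask then closes ring B (C5–C10) and ring A (C2–C3). The C1 oxygen is removed, the esters are reduced and the diol is acetylated.
4. Stereochemistry: C13 comes from citronellol and C9 from the catalyst in step 5. C10 and C5 are set from C9 in the key step (allylic strain in the enolate, chair-like closure). No centre is epimerisable afterwards.

Key step: step 9

Assumption: one of the two pseudoenantiomeric catalysts is taken to give the (R) centre at C9 in step 5; the sense of induction is to be established on the first run.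

**Route**

Step 1
Reactants: 1 (S)-citronellol
Product: 2 (3S)-3,7-dimethyloct-6-en-1-yl 2,2-dimethylpropanoate
Conditions: pivaloyl chloride, pyridine, DMAP (cat.), CH2Cl2, 0 → 23 °C
Reagents that add atoms: pivaloyl chloride CC(C)(C)C(Cl)=O
Why: Acylation of the primary alcohol (nucleophilic acyl substitution) gives a pivalate that should survive amine bases and one equivalent of hydride and is removed in step 13; no stereocentre is touched.

Step 2
Reactants: 2 (3S)-3,7-dimethyloct-6-en-1-yl 2,2-dimethylpropanoate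
Product: 4 (3S)-3-methyl-6-oxohexyl 2,2-dimethylpropanoate, via ozonide 3 (not isolated)
Conditions: O3, CH2Cl2, −78 °C; then Me2S, −78 → 23 °C
Reagents that add atoms: ozone [O-][O+]=O
Why: Ozonolysis of the trisubstituted alkene with reductive work-up gives the aldehyde whose carbonyl carbon becomes C9; the C13 centre is not enolisable.

Step 3
Reactants: 4 (3S)-3-methyl-6-oxohexyl 2,2-dimethylpropanoate; 5 but-3-en-2-one
Product: 6 (3S)-6-hydroxy-3-methyl-7-methylidene-8-oxononyl 2,2-dimethylpropanoate (both C6 epimers)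
Conditions: DABCO (0.5 equiv), 1,4-dioxane/H2O, 23 °C
Reagents that add atoms: none
Why: The Morita–Baylis–Hillman reaction joins the α-carbon of the enone to the aldehyde, forming C9–C10 and keeping the C20 methylidene; both carbinol epimers are acceptable because step 5 is stereoconvergent.

Step 4
Reactants: 6 (3S)-6-hydroxy-3-methyl-7-methylidene-8-oxononyl 2,2-dimethylpropanoate
Product: 7 (3S)-6-[(tert-butoxycarbonyl)oxy]-3-methyl-7-methylidene-8-oxononyl 2,2-dimethylpropanoate (both C6 epimers)
Conditions: di-tert-butyl dicarbonate, DMAP (cat.), CH2Cl2, 0 → 23 °C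
Reagents that add atoms: di-tert-butyl dicarbonate CC(C)(C)OC(=O)OC(=O)OC(C)(C)C
Why: O-Acylation of the allylic alcohol gives the carbonate, which is both the leaving group and the source of the tert-butoxide base in step 5.

Step 5
Reactants: 7 (3S)-6-[(tert-butoxycarbonyl)oxy]-3-methyl-7-methylidene-8-oxononyl 2,2-dimethylpropanoate; 8 trimethyl phosphonoacetate
Product: 9 methyl (3R,6S)-2-(dimethoxyphosphoryl)-6-methyl-3-(3-oxobut-1-en-2-yl)-8-(pivaloyloxy)octanoate (both C2 epimers)
Conditions: (DHQD)2PHAL or (DHQ)2PHAL (10 mol%, the one giving the (R) centre at C9), toluene, 40 °C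
Reagents that add atoms: none
Why: Lewis-base-catalysed asymmetric allylic alkylation of a Morita–Baylis–Hillman carbonate (two successive SN2′ displacements with loss of CO2 and tert-butanol) should form C8–C9, keep the methylidene and set C9 as (R) under catalyst control from both carbinol epimers.

Step 6
Reactants: 10 3-hydroxy-2,2-dimethylpropanal; 11 (triphenylphosphoranylidene)acetaldehyde
Product: 12 (2E)-5-hydroxy-4,4-dimethylpent-2-enal
Conditions: toluene, 90 °C
Reagents that add atoms: none
Why: Wittig olefination with a stabilised formyl ylide should give the (E)-enal that carries C3–C7; the α-quaternary aldehyde cannot enolise.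

Step 7
Reactants: 9 methyl (3R,6S)-2-(dimethoxyphosphoryl)-6-methyl-3-(3-oxobut-1-en-2-yl)-8-(pivaloyloxy)octanoate; 12 (2E)-5-hydroxy-4,4-dimethylpent-2-enal
Product: 13 methyl (2E,4E)-7-hydroxy-6,6-dimethyl-2-[(4R,7S)-7-methyl-3-methylidene-2-oxo-9-(pivaloyloxy)nonan-4-yl]hepta-2,4-dienoate
Conditions: LiCl, DBU, MeCN, 0 → 23 °C
Reagents that add atoms: none
Why: Horner–Wadsworth–Emmons olefination of an α-substituted phosphonoacetate should give the (E)-trisubstituted enoate, which places C9 cis to C6 as ring B closure requires; the mild amine base should leave the methylidene ketone and the C9 centre (not α to a carbonyl) untouched.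

Step 8
Reactants: 13 methyl (2E,4E)-7-hydroxy-6,6-dimethyl-2-[(4R,7S)-7-methyl-3-methylidene-2-oxo-9-(pivaloyloxy)nonan-4-yl]hepta-2,4-dienoate
Product: 14 methyl (2E,4E)-6,6-dimethyl-2-[(4R,7S)-7-methyl-3-methylidene-2-oxo-9-(pivaloyloxy)nonan-4-yl]-7-oxohepta-2,4-dienoate
Conditions: DMP (1,1,1-triacetoxy-1,1-dihydro-1,2-benziodoxol-3(1H)-one), CH2Cl2, 0 → 23 °C
Reagents that add atoms: none
Why: Periodinane oxidation of the neopentyl primary alcohol gives the non-enolisable C3 aldehyde under neutral conditions that the enone and dienoate tolerate.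

Step 9
Reactants: 14 methyl (2E,4E)-6,6-dimethyl-2-[(4R,7S)-7-methyl-3-methylidene-2-oxo-9-(pivaloyloxy)nonan-4-yl]-7-oxohepta-2,4-dienoate
Product: 18 methyl (5S,9R,10S,13S)-1-oxo-15-(pivaloyloxy)labda-2,7-dien-17-oate, via copper enolate 15 (not isolated), via keto aldehyde 16 (not isolated), via ketol 17 (not isolated)
Conditions: [(Ph3P)CuH]6 (0.2 equiv), toluene, −40 → 0 °C; then MeOH, DBU, 60 °C
Reagents that add atoms: none
Why: Proposed new method: [(Ph3P)CuH]6 should add hydride to the unhindered C20 methylidene carbon of the enone in preference to the δ-hindered dienoate and the α-quaternary aldehyde, which turns C20 into the angular methyl and gives the tetrasubstituted C10 enolate 15 with fixed regiochemistry. The enolate then adds to C5, the δ-carbon of the 2,4-dienoate and the only electrophilic carbon it can reach through a six-membered transition state (attack at C7 would need a four-membered one), closing ring B in a 6-(enolexo)-endo-trig vinylogous Michael addition to give 16 after protonation. With C10 now quaternary the C1 ketone can enolise only towards C2, and under DBU this enolate closes ring A on the C3 aldehyde in a 6-(enolendo)-exo-trig aldol addition (17) followed by E1cB loss of water, while the same base moves the ester alkene into conjugation at C7=C8. The closest known reactions are copper hydride-triggered reductive Michael and reductive aldol cyclisations of enones and the aldol condensation that ends a Robinson annulation; what is new is their union on a dienoate in one flask. C10 is set by C9, because allylic 1,3-strain keeps the C9–H bond in the plane of the enolate beside C1, so the dienoate arm can reach C10 only from the face that leaves the C1 carbon equatorial and the new methyl axial, and the chair-like closure with the (E)-C5=C6 alkene places the CMe2CHO group equatorial, which should give the trans ring fusion with H5 and H9 on the same face (5S and 10S from 9R). The step needs chemoselective hydride delivery (secured by the steric difference between the three acceptors), one enolate regioisomer (secured by the methylidene) and one enolate face (secured by the C9 centre).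

Step 10
Reactants: 18 methyl (5S,9R,10S,13S)-1-oxo-15-(pivaloyloxy)labda-2,7-dien-17-oate
Product: 19 methyl (5S,9R,10S,13S)-15-(pivaloyloxy)-1-(tosylhydrazono)labda-2,7-dien-17-oate
Conditions: p-toluenesulfonyl hydrazide, AcOH (cat.), EtOH, 70 °C
Reagents that add atoms: p-toluenesulfonyl hydrazide Cc1ccc(cc1)S(=O)(=O)NN
Why: Condensation at C1, the only ketone, gives the α,β-unsaturated tosylhydrazone; conjugate addition at C3 is disfavoured by the adjacent quaternary C4.

Step 11
Reactants: 19 methyl (5S,9R,10S,13S)-15-(pivaloyloxy)-1-(tosylhydrazono)labda-2,7-dien-17-oate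
Product: 21 methyl (5S,9R,10S,13S)-15-(pivaloyloxy)labda-1,7-dien-17-oate, via allylic diazene 20 (not isolated)
Conditions: catecholborane, CHCl3, 0 °C; then NaOAc·3H2O, 65 °C
Reagents that add atoms: none
Why: Hydride reduction of the unsaturated tosylhydrazone and acetate-induced loss of sulfinate give diazene 20, which loses N2 with a 1,5-hydrogen shift that leaves C3 as CH2 and the alkene at C1=C2 (reductive deoxygenation with alkene transposition); the esters are inert.

Step 12
Reactants: 21 methyl (5S,9R,10S,13S)-15-(pivaloyloxy)labda-1,7-dien-17-oate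
Product: 22 methyl (5S,9R,10S,13S)-15-(pivaloyloxy)labd-7-en-17-oate
Conditions: H2 (1 atm), RhCl(PPh3)3 (5 mol%), benzene/EtOH, 23 °C
Reagents that add atoms: none
Why: Homogeneous hydrogenation with RhCl(PPh3)3 should reduce the cis-disubstituted C1=C2 alkene and leave the trisubstituted, ester-conjugated C7=C8 alkene; no stereocentre is formed.

Step 13
Reactants: 22 methyl (5S,9R,10S,13S)-15-(pivaloyloxy)labd-7-en-17-oate
Product: 23 (5S,9R,10S,13S)-labd-7-ene-15,17-diol
Conditions: i-Bu2AlH (6 equiv), CH2Cl2, −78 → 0 °C; aqueous potassium sodium tartrate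
Reagents that add atoms: none
Why: Excess diisobutylaluminium hydride reduces the conjugated methyl ester to the allylic alcohol (1,2-reduction) and cleaves the pivalate in the same operation.

Step 14
Reactants: 23 (5S,9R,10S,13S)-labd-7-ene-15,17-diol
Product: 24 (5S,9R,10S,13S)-labd-7-ene-15,17-diyl diacetate
Conditions: Ac2O, pyridine, DMAP (cat.), CH2Cl2, 23 °C
Reagents that add atoms: acetic anhydride CC(=O)OC(C)=O
Why: Acetylation of both primary alcohols under nucleophilic catalysis gives the target.

**Compound list**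

1 | (S)-citronellol | OCC[C@@H](C)CCC=C(C)C | starting material
2 | (3S)-3,7-dimethyloct-6-en-1-yl 2,2-dimethylpropanoate | CC(C)(C)C(=O)OCC[C@@H](C)CCC=C(C)C | intermediate
3 | (3S)-5-(5,5-dimethyl-1,2,4-trioxolan-3-yl)-3-methylpentyl 2,2-dimethylpropanoate (ozonide) | CC(C)(C)C(=O)OCC[C@@H](C)CCC1OOC(C)(C)O1 | intermediate
4 | (3S)-3-methyl-6-oxohexyl 2,2-dimethylpropanoate | CC(C)(C)C(=O)OCC[C@@H](C)CCC=O | intermediate
5 | but-3-en-2-one | CC(=O)C=C | starting material
6 | (3S)-6-hydroxy-3-methyl-7-methylidene-8-oxononyl 2,2-dimethylpropanoate (C6 epimers) | CC(C)(C)C(=O)OCC[C@@H](C)CCC(O)C(=C)C(C)=O | intermediate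
7 | (3S)-6-[(tert-butoxycarbonyl)oxy]-3-methyl-7-methylidene-8-oxononyl 2,2-dimethylpropanoate (C6 epimers) | CC(C)(C)C(=O)OCC[C@@H](C)CCC(OC(=O)OC(C)(C)C)C(=C)C(C)=O | intermediate
8 | trimethyl phosphonoacetate | COC(=O)CP(=O)(OC)OC | starting material
9 | methyl (3R,6S)-2-(dimethoxyphosphoryl)-6-methyl-3-(3-oxobut-1-en-2-yl)-8-(pivaloyloxy)octanoate (C2 epimers) | CC(C)(C)C(=O)OCC[C@@H](C)CC[C@@H](C(C(=O)OC)P(=O)(OC)OC)C(=C)C(C)=O | intermediate
10 | 3-hydroxy-2,2-dimethylpropanal | CC(C)(CO)C=O | starting material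
11 | (triphenylphosphoranylidene)acetaldehyde | O=CC=P(c1ccccc1)(c1ccccc1)c1ccccc1 | starting material
12 | (2E)-5-hydroxy-4,4-dimethylpent-2-enal | OCC(C)(C)/C=C/C=O | intermediate
13 | methyl (2E,4E)-7-hydroxy-6,6-dimethyl-2-[(4R,7S)-7-methyl-3-methylidene-2-oxo-9-(pivaloyloxy)nonan-4-yl]hepta-2,4-dienoate | CC(C)(C)C(=O)OCC[C@@H](C)CC[C@@H](/C(C(=O)OC)=C\C=C\C(C)(C)CO)C(=C)C(C)=O | intermediate
14 | methyl (2E,4E)-6,6-dimethyl-2-[(4R,7S)-7-methyl-3-methylidene-2-oxo-9-(pivaloyloxy)nonan-4-yl]-7-oxohepta-2,4-dienoate | CC(C)(C)C(=O)OCC[C@@H](C)CC[C@@H](/C(C(=O)OC)=C\C=C\C(C)(C)C=O)C(=C)C(C)=O | intermediate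
15 | copper enolate of 14 after hydride addition to C20 (phosphine ligands not drawn) | CC(C)(C)C(=O)OCC[C@@H](C)CC[C@@H](/C(C(=O)OC)=C\C=C\C(C)(C)C=O)C(C)=C(C)O[Cu] | intermediate
16 | methyl (4S,5S,6R)-5-acetyl-5-methyl-4-(2-methyl-1-oxopropan-2-yl)-6-[(3S)-3-methyl-5-(pivaloyloxy)pentyl]cyclohex-1-ene-1-carboxylate | CC(C)(C)C(=O)OCC[C@@H](C)CC[C@H]1C(C(=O)OC)=CC[C@@H](C(C)(C)C=O)[C@]1(C)C(C)=O | intermediate
17 | methyl (5S,9R,10S,13S)-3-hydroxy-1-oxo-15-(pivaloyloxy)labd-7-en-17-oate (C3 epimers) | CC(C)(C)C(=O)OCC[C@@H](C)CC[C@H]1C(C(=O)OC)=CC[C@H]2C(C)(C)C(O)CC(=O)[C@]12C | intermediate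
18 | methyl (5S,9R,10S,13S)-1-oxo-15-(pivaloyloxy)labda-2,7-dien-17-oate | CC(C)(C)C(=O)OCC[C@@H](C)CC[C@H]1C(C(=O)OC)=CC[C@H]2C(C)(C)C=CC(=O)[C@]12C | intermediate
19 | methyl (5S,9R,10S,13S)-15-(pivaloyloxy)-1-(tosylhydrazono)labda-2,7-dien-17-oate | CC(C)(C)C(=O)OCC[C@@H](C)CC[C@H]1C(C(=O)OC)=CC[C@H]2C(C)(C)C=CC(=NNS(=O)(=O)c3ccc(C)cc3)[C@]12C | intermediate
20 | methyl (5S,9R,10S,13S)-1-diazenyl-15-(pivaloyloxy)labda-2,7-dien-17-oate (C1 epimers) | CC(C)(C)C(=O)OCC[C@@H](C)CC[C@H]1C(C(=O)OC)=CC[C@H]2C(C)(C)C=CC(N=N)[C@]12C | intermediate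
21 | methyl (5S,9R,10S,13S)-15-(pivaloyloxy)labda-1,7-dien-17-oate | CC(C)(C)C(=O)OCC[C@@H](C)CC[C@H]1C(C(=O)OC)=CC[C@H]2C(C)(C)CC=C[C@]12C | intermediate
22 | methyl (5S,9R,10S,13S)-15-(pivaloyloxy)labd-7-en-17-oate | CC(C)(C)C(=O)OCC[C@@H](C)CC[C@H]1C(C(=O)OC)=CC[C@H]2C(C)(C)CCC[C@]12C | intermediate
23 | (5S,9R,10S,13S)-labd-7-ene-15,17-diol | OCC[C@@H](C)CC[C@H]1C(CO)=CC[C@H]2C(C)(C)CCC[C@]12C | intermediate
24 | (5S,9R,10S,13S)-labd-7-ene-15,17-diyl diacetate | CC(=O)OCC[C@@H](C)CC[C@H]1C(COC(C)=O)=CC[C@H]2C(C)(C)CCC[C@]12C | target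

**Count**

Total steps: 14. Longest linear sequence: 13 (steps 1–5 and 7–14).

**Steps most likely to fail**

Step 9 (proposed new method). Three processes could defeat it: hydride transfer to the aldehyde or the dienoate instead of the methylidene ketone; protonation of the copper enolate before it adds to the congested C5, which would give plain conjugate reduction; and closure through the other enolate face, which would give the cis ring fusion. The fallback uses known chemistry and keeps the aldehyde out of the hydride step. It sets out from 13, which is silylated (TBSCl, imidazole) to methyl (2E,4E)-7-[(tert-butyldimethylsilyl)oxy]-6,6-dimethyl-2-[(4R,7S)-7-methyl-3-methylidene-2-oxo-9-(pivaloyloxy)nonan-4-yl]hepta-2,4-dienoate F1. Lithium tri-sec-butylborohydride in THF at −78 °C then reduces the methylidene ketone in the conjugate sense, and the lithium enolate should undergo the same intramolecular Michael addition (tandem conjugate reduction–Michael cyclisation). After DBU to conjugate the ester this should give methyl (4S,5S,6R)-5-acetyl-4-{1-[(tert-butyldimethylsilyl)oxy]-2-methylpropan-2-yl}-5-methyl-6-[(3S)-3-methyl-5-(pivaloyloxy)pentyl]cyclohex-1-ene-1-carboxylate F2. HF·pyridine frees methyl (4S,5S,6R)-5-acetyl-4-(1-hydroxy-2-methylpropan-2-yl)-5-methyl-6-[(3S)-3-methyl-5-(pivaloyloxy)pentyl]cyclohex-1-ene-1-carboxylate F3, DMP oxidation gives 16 as an isolated compound, and pyrrolidine/AcOH in toluene at 80 °C (aldol condensation) closes ring A, so the route is rejoined at 18.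

Step 5. The enantioselectivity may be low for a carbonate derived from an aliphatic aldehyde, the nucleophile may attack C20 directly to give the linear isomer, and a second molecule of nucleophile may add to the product enone. The fallback gives up catalyst control in favour of separation. It sets out from 7, which with achiral DABCO and 8 should give 9 together with its C9 epimer methyl (3S,6S)-2-(dimethoxyphosphoryl)-6-methyl-3-(3-oxobut-1-en-2-yl)-8-(pivaloyloxy)octanoate F4. The two are diastereomers because of the fixed C13 centre and would be separated by preparative HPLC on a chiral stationary phase; the route is rejoined at 9.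

Step 10. Condensation at the C1 carbonyl beside the quaternary C10 may be slow or incomplete, and the hydrazide may add in the conjugate sense under forcing conditions. The fallback removes the oxygen by a radical route. It sets out from 18, which under Luche conditions (NaBH4, CeCl3·7H2O, MeOH) should give methyl (5S,9R,10S,13S)-1-hydroxy-15-(pivaloyloxy)labda-2,7-dien-17-oate F5. Hydrogenation (H2, RhCl(PPh3)3) gives methyl (5S,9R,10S,13S)-1-hydroxy-15-(pivaloyloxy)labd-7-en-17-oate F6, and NaH, CS2, MeI give the xanthate methyl (5S,9R,10S,13S)-1-{[(methylsulfanyl)carbonothioyl]oxy}-15-(pivaloyloxy)labd-7-en-17-oate F7. Barton–McCombie deoxygenation (Bu3SnH, AIBN, toluene, 110 °C) then rejoins the route at 22.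

Further compounds
F1 | step 9 | methyl (2E,4E)-7-[(tert-butyldimethylsilyl)oxy]-6,6-dimethyl-2-[(4R,7S)-7-methyl-3-methylidene-2-oxo-9-(pivaloyloxy)nonan-4-yl]hepta-2,4-dienoate | CC(C)(C)C(=O)OCC[C@@H](C)CC[C@@H](/C(C(=O)OC)=C\C=C\C(C)(C)CO[Si](C)(C)C(C)(C)C)C(=C)C(C)=O
F2 | step 9 | methyl (4S,5S,6R)-5-acetyl-4-{1-[(tert-butyldimethylsilyl)oxy]-2-methylpropan-2-yl}-5-methyl-6-[(3S)-3-methyl-5-(pivaloyloxy)pentyl]cyclohex-1-ene-1-carboxylate | CC(C)(C)C(=O)OCC[C@@H](C)CC[C@H]1C(C(=O)OC)=CC[C@@H](C(C)(C)CO[Si](C)(C)C(C)(C)C)[C@]1(C)C(C)=O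
F3 | step 9 | methyl (4S,5S,6R)-5-acetyl-4-(1-hydroxy-2-methylpropan-2-yl)-5-methyl-6-[(3S)-3-methyl-5-(pivaloyloxy)pentyl]cyclohex-1-ene-1-carboxylate | CC(C)(C)C(=O)OCC[C@@H](C)CC[C@H]1C(C(=O)OC)=CC[C@@H](C(C)(C)CO)[C@]1(C)C(C)=O
F4 | step 5 | methyl (3S,6S)-2-(dimethoxyphosphoryl)-6-methyl-3-(3-oxobut-1-en-2-yl)-8-(pivaloyloxy)octanoate (C2 epimers) | CC(C)(C)C(=O)OCC[C@@H](C)CC[C@H](C(C(=O)OC)P(=O)(OC)OC)C(=C)C(C)=O
F5 | step 10 | methyl (5S,9R,10S,13S)-1-hydroxy-15-(pivaloyloxy)labda-2,7-dien-17-oate (C1 epimers) | CC(C)(C)C(=O)OCC[C@@H](C)CC[C@H]1C(C(=O)OC)=CC[C@H]2C(C)(C)C=CC(O)[C@]12C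
F6 | step 10 | methyl (5S,9R,10S,13S)-1-hydroxy-15-(pivaloyloxy)labd-7-en-17-oate (C1 epimers) | CC(C)(C)C(=O)OCC[C@@H](C)CC[C@H]1C(C(=O)OC)=CC[C@H]2C(C)(C)CCC(O)[C@]12C
F7 | step 10 | methyl (5S,9R,10S,13S)-1-{[(methylsulfanyl)carbonothioyl]oxy}-15-(pivaloyloxy)labd-7-en-17-oate (C1 epimers) | CC(C)(C)C(=O)OCC[C@@H](C)CC[C@H]1C(C(=O)OC)=CC[C@H]2C(C)(C)CCC(OC(=S)SC)[C@]12C
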